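## Analysis of the target

Target 20 is a flavonol, a 2-aryl-4H-chromen-4-one. Ring A (C4a to C8a) carries free hydroxyls on C5 and C7, ring C carries the C4 carbonyl and a sulfate monoester on O3, and ring B carries a sulfate monoester on O3' beside a free hydroxyl on O4'. The molecule is planar and achiral, so stereocentres appear only transiently, in intermediates with a reduced ring C, and none has to be controlled. The fifteen-carbon skeleton is simple; the difficulty is to tell five oxygens apart, since O3 and O3' must be sulfated while O5, O7 and O4' stay free, and O3' and O4' are neighbours on one ring. The sulfate monoesters are the sensitive groups: ionic, hard to purify and cleaved by acid, the enol-type 3-O-sulfate most easily, so they must be introduced near the end and followed only by neutral chemistry. Ring A is a phloroglucinol ether and is prone to oxidation and to alkylation at carbon. The strategy rests on one feature: C4 is a benzylic carbon on C4a, ortho to the C8a–O1 bond of this electron-rich ring, so O1–C8a–C4a–C4 can be raised as an ortho-quinone methide (a 1-oxadiene). The C2=C3 unit can then be delivered, with ring B and both of its oxygens, as an enol ether. The cycloaddition gives ring C at the chroman level, so C4 has to be oxidised and ring C aromatised afterwards.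

## Retrosynthetic reasoning

**20 to 19.** The last bonds cut are the three O–benzyl bonds on O5, O7 and O4'. Sulfate monoester salts are inert to neutral hydrogenolysis, so debenzylation can be the final step and nothing harsher follows the sulfation. The forward reaction must remove three benzyl groups without touching the O–S bonds or the C2=C3 bond.

**19 to 18.** Both O–S bonds are cut together. Diol 18 has free hydroxyls only on O3 and O3', so the sulfation needs no selection and can be forced to completion. This moves the whole differentiation problem into protecting groups: the oxygens that end as sulfates share one acid-labile acetal, and those that end as hydroxyls share benzyl.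

**18 to 16, through 17.** In the reverse sense a silanol is added across C2=C3 and the two acetals are restored, which gives the 2-silyloxy chroman-4-one 16. In the forward sense one acid treatment should expel the silanol from the β-silyloxy ketone (giving the pyranone 17) and cleave both acetals. The aromatisation of ring C therefore costs no step of its own.

**16 to 15 to 14.** The C4 carbonyl is taken back through alcohol 15 to the methylene of chroman 14. C4 of 14 is benzylic to a ring with oxygen donors at both ortho positions and at the para position. This is the ideal site for hydride abstraction by a high-potential quinone, a reaction well established for 5,7-dialkoxy flavans, and no other C–H bond of 14 is comparably activated. The other order (elimination to a 4H-chromene, then radical oxygenation) was judged less secure: that enol ether would be sensitive to air and acid, and its allyl radical is spread over C4 and C2. It is kept in reserve.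

**14 to 13 plus 7.** The bonds C3–C4 and O1–C2 are cut, which opens ring C into methide 13 and silyl enol ether 7. This is the one disconnection that makes both bonds of ring C at once from fragments in which all five oxygens are already differentiated. The polarity is matched: C4 of 13 is electrophilic, the CH carbon of 7 is nucleophilic, and the charge that develops on C2 is stabilised by the silyloxy group and by ring B. The forward reaction must release 13 under conditions that 7 survives, and must give this regiochemistry.

**13 to 11 to 10.** Methide 13 cannot be stored; it is released from the O-Boc salicyl alcohol 11 when a magnesium base forms the alkoxide, the carbonate shifts to the benzylic oxygen and is expelled. Alcohol 11 comes from aldehyde 10 by hydride addition. Adding a complex hydride to 10 in the presence of 7 in one flask was considered and set aside: hydride left in the flask would reduce 13 to the 2-methylphenol, and a protic co-solvent would add to it. The hydride is therefore delivered by an electrophilic boron hydride, which gives a neutral borate and not an alkoxide, and the methide is released in a separate step by one equivalent of base.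

**10 to 9 to 8.** The carbonate and two O–benzyl bonds are cut. The selection among the three hydroxyls of 8 comes from hydrogen bonding: the hydroxyl chelated to the formyl group is the least nucleophilic, so two equivalents of benzylating agent leave it free. This oxygen becomes O1.

**7 to 6 to 5 to 2 to 1.** The O–Si bond of 7 is cut to ketone 6, which has only one enolisable carbon. The two acetals of 6 are put on together from diol 5, because O3 and O3' share the same fate. The future O3 is introduced by oxidation of a silyl enol ether of 2 (Rubottom oxidation). The benzyl on O4' is placed first, by the higher acidity of the hydroxyl para to the acetyl group of 1.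

## Alternatives that were turned down

**Alternative 1:** cyclic sulfate across O3' and O4'.
- **Disconnection:** no C–C bond is cut. The skeleton is bought as quercetin A1, and the O3' sulfate is traced back to a five-membered cyclic sulfate A3 spanning O3' and O4', made from catechol A2, whose O3 already carries a trichloroethyl-protected sulfate.
- **Forward key step:** 1,1'-sulfonyldiimidazole with Cs2CO3 ties the two ring B hydroxyls of A2 together through sulfur (two O–S bonds, one new ring) to give A3. A nucleophile then opens the ring at sulfur and expels the better leaving group, the O4' phenoxide, which is conjugated through C2 with the C4 carbonyl; the sulfate stays on O3'.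
- **For:** it is the shortest plan, builds no skeleton, and solves the O3'/O4' problem by an intrinsic electronic bias without a protecting group on ring B.
- **Against:**
  - The bias between the two phenoxides is modest, so some 4'-sulfated regioisomer must be expected, and as an ionic isomer of 20 it would be very hard to remove.
  - The opening nucleophile must attack the cyclic sulfate but neither the trichloroethyl sulfate diester on O3 nor the pyranone.
  - Making A2 from A1 requires O5 and O7 to be benzylated while O3 stays available, although O3 is more reactive than the chelated O5; this costs a protecting-group detour.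
- **Comparison:** Alternative 1 is clearly stronger in step economy. The chosen strategy offers instead that every oxygen has its fate fixed by construction (acetal where sulfate, benzyl where hydroxyl) and that the only regiochemical separation happens at compound 2, a simple neutral solid. As a de novo route it also allows labelled or ring-modified analogues.

**Alternative 2:** polyketide cyclisation.
- **Disconnection:** ring A itself is opened. The C4a–C5 bond (Claisen) and the O1–C2 bond (oxa-Michael) are cut, leading back to the open-chain cinnamoyl triketo ester A4.
- **Forward key step:** Mg(OMe)2 in methanol lets the C6 carbanion of A4 attack the ester carbonyl, closing ring A as a phloroglucinol. The resulting 2'-hydroxychalcone closes ring C by conjugate addition of a phenoxide to give racemic flavanone A5.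
- **For:** it is biomimetic, forms two rings in one flask from an acyclic precursor, uses cheap reagents, and has the C4 carbonyl present from the start.
- **Against:**
  - A4 is a tetracarbonyl chain with several enolisable positions. Aldol-type closure (C2 onto C7) and lactonisation to a styryl pyranone compete with the required Claisen mode, and only magnesium chelation enforces the choice.
  - A5 has free hydroxyls on O5 and O7 and lacks both O3 and the C2=C3 bond. Protection of ring A, dehydrogenation and oxygenation at C3 would still follow, each on an electron-rich, oxidation-prone intermediate.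
- **Comparison:** Alternative 2 is stronger on the oxidation state of C4. The chosen strategy brings O3 in with the dienophile and has all protecting groups in place before ring C is formed, so only the C4 oxidation remains after the key step.

**Alternative 3:** carbonylative coupling.
- **Disconnection:** the bonds C4a–C4 and C4–C3 are cut and C4 comes from carbon monoxide; the components are aryl iodide A6, carbon monoxide and ketone 6.
- **Forward key step:** Pd(OAc)2 with Xantphos and NaOC(CH3)3 under carbon monoxide. A6 adds oxidatively to zerovalent palladium, carbon monoxide inserts, and the aroyl palladium species acylates the enolate of 6 to give the racemic 2-alkoxy-1,3-diketone A7. No ring closes.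
- **For:** it is a convergent three-component union, uses the same ketone 6, and delivers C4 directly as a ketone, so no late C–H oxidation is needed; cyclodehydration of a 1,3-diketone to the chromone is classical.
- **Against:**
  - A6 is flanked by two ortho benzyloxy groups on a very electron-rich ring. Oxidative addition is slow, insertion and reductive elimination are hindered, and protodehalogenation, non-carbonylative arylation, O-acylation and capture of the acyl species by the alkoxide base all compete.
  - A7 still lacks ring C. One of two equivalent ortho benzyl ethers must be removed selectively before cyclisation. A chelating Lewis acid would threaten the acetals, and hydrogenolysis would also strip O7 and O4' and erase the differentiation.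
- **Comparison:** Alternative 3 is stronger in oxidation-level economy; it needs no counterpart of steps 9 and 10. The chosen strategy closes ring C in the same step that forms the C–C bond, using a ring A oxygen already distinguished from its ortho twin as the carbonate, and it needs no transition metal on a hindered substrate.

Key step: step 8

Assumption: the sulfate monoesters 19 and 20 are written as free acids, as in the target formula; in the flask they would be handled as ammonium or sodium salts, and the acid form corresponds to a brief cation exchange in the cold.

## Route

**Step 1**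
Reactants: 1 3',4'-dihydroxyacetophenone
Product: 2 1-[4-(benzyloxy)-3-hydroxyphenyl]ethan-1-one
Conditions: BnBr (1.05 equiv), NaHCO3, NaI (cat.), DMF, 40 °C
Reagents that add atoms: benzyl bromide, BrCc1ccccc1
Why: Williamson etherification under a weak base; the 4-hydroxyl, para to the acetyl group, is the more acidic phenol and the only one appreciably ionised by NaHCO3, so it should be alkylated selectively, and any isomeric or doubly benzylated material is removed at this stage by crystallisation.

**Step 2**
Reactants: 2 1-[4-(benzyloxy)-3-hydroxyphenyl]ethan-1-one
Product: 5 1-[4-(benzyloxy)-3-hydroxyphenyl]-2-hydroxyethan-1-one, via bis(trimethylsilyl) enol ether 3 (not isolated), via α-silyloxy ketone 4 (not isolated)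
Conditions: TMSOTf (2.3 equiv), Et3N, CH2Cl2, 0 °C, evaporate; mCPBA, NaHCO3, CH2Cl2, −10 °C; 1 M HCl–THF, rt
Reagents that add atoms: 3-chloroperoxybenzoic acid (mCPBA), O=C(OO)c1cccc(Cl)c1
Why: Rubottom oxidation; silylation gives the aryl silyl ether and the silyl enol ether of the methyl ketone (3), the peracid epoxidises the electron-rich enol double bond much faster than it attacks the arene or the ketone, and silyl migration gives 4, whose two silyl groups are lost in dilute acid. The phenol is masked only in passing, which saves a separate protection step.

**Step 3**
Reactants: 5 1-[4-(benzyloxy)-3-hydroxyphenyl]-2-hydroxyethan-1-one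
Product: 6 1-[4-(benzyloxy)-3-(methoxymethoxy)phenyl]-2-(methoxymethoxy)ethan-1-one
Conditions: MOMCl (3 equiv), i-Pr2NEt, CH2Cl2, 0 °C → rt
Reagents that add atoms: chloromethyl methyl ether, COCCl
Why: O-alkylation of the phenol and of the primary ketol hydroxyl with an α-chloro ether and an amine base; both oxygens that will later carry sulfate receive the same acid-labile acetal in one operation.

**Step 4**
Reactants: 6 1-[4-(benzyloxy)-3-(methoxymethoxy)phenyl]-2-(methoxymethoxy)ethan-1-one
Product: 7 (Z)-tert-butyl{[1-(4-(benzyloxy)-3-(methoxymethoxy)phenyl)-2-(methoxymethoxy)ethenyl]oxy}dimethylsilane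
Conditions: TBSOTf (1.3 equiv), Et3N, CH2Cl2, 0 °C
Reagents that add atoms: tert-butyldimethylsilyl trifluoromethanesulfonate, CC(C)(C)[Si](C)(C)OS(=O)(=O)C(F)(F)F
Why: Soft enolisation of an aryl ketone with a silyl triflate and an amine; only one α-carbon bears hydrogen, and the Z isomer (silyloxy and methoxymethoxy cis, aryl trans to the methoxymethoxy group) is expected because it avoids allylic strain with the aryl ring. The geometry has no consequence later, and the excess amine keeps the acetals safe from the silyl triflate.

**Step 5**
Reactants: 8 2,4,6-trihydroxybenzaldehyde
Product: 9 2,4-bis(benzyloxy)-6-hydroxybenzaldehyde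
Conditions: BnBr (2.05 equiv), K2CO3, DMF, 0 °C → rt
Reagents that add atoms: benzyl bromide, BrCc1ccccc1
Why: Williamson etherification; the hydroxyl hydrogen-bonded to the formyl group is the least nucleophilic, so two equivalents of halide should alkylate the para oxygen and one ortho oxygen and leave the chelated phenol, the future O1, free.

**Step 6**
Reactants: 9 2,4-bis(benzyloxy)-6-hydroxybenzaldehyde
Product: 10 3,5-bis(benzyloxy)-2-formylphenyl tert-butyl carbonate
Conditions: Boc2O, i-Pr2NEt, DMAP (cat.), THF, 0 °C → rt
Reagents that add atoms: di-tert-butyl dicarbonate, CC(C)(C)OC(=O)OC(=O)OC(C)(C)C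
Why: DMAP-catalysed O-acylation of the single free phenol to the aryl tert-butyl carbonate, the group that later transfers to the benzylic oxygen and leaves.

**Step 7**
Reactants: 10 3,5-bis(benzyloxy)-2-formylphenyl tert-butyl carbonate
Product: 11 3,5-bis(benzyloxy)-2-(hydroxymethyl)phenyl tert-butyl carbonate
Conditions: BH3·THF, THF, −10 °C; MeOH
Reagents that add atoms: none
Why: Carbonyl reduction by an electrophilic borane; the aldehyde becomes a neutral alkoxyborane and not a free alkoxide, so the carbonate should stay on the phenolic oxygen and no methide is released at this stage. Neutral methanolysis frees the alcohol, which is used without chromatography on acidic media.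

**Step 8**
Reactants: 11 3,5-bis(benzyloxy)-2-(hydroxymethyl)phenyl tert-butyl carbonate; 7 (Z)-tert-butyl{[1-(4-(benzyloxy)-3-(methoxymethoxy)phenyl)-2-(methoxymethoxy)ethenyl]oxy}dimethylsilane
Product: 14 5,7-bis(benzyloxy)-2-[4-(benzyloxy)-3-(methoxymethoxy)phenyl]-2-[(tert-butyldimethylsilyl)oxy]-3-(methoxymethoxy)chromane (racemic), via magnesium phenoxide carbonate 12 (not isolated), via ortho-quinone methide 13 (not isolated)
Conditions: t-BuMgCl (1.05 equiv), 7 (2 equiv), THF, −78 °C → rt
Reagents that add atoms: none
Why: tert-Butylmagnesium chloride deprotonates 11, the magnesium alkoxide attacks the neighbouring aryl carbonate so that the Boc group shifts from the phenolic to the benzylic oxygen (12), and the magnesium phenoxide expels tert-butyl carbonate in a 1,4-elimination to release methide 13 at low temperature. Methide 13 is a 1-oxadiene with a low-lying LUMO and 7 is an alkene with two oxygen donors, so the union is a hetero-Diels–Alder reaction of inverse electron demand; the closest known reaction type is the magnesium-triggered release of ortho-quinone methides from O-Boc salicyl alcohols and their capture by enol ethers and silyl enol ethers to give 2-oxygenated chromans. Ring C closes in a [4+2] cycloaddition that forms C3–C4 and O1–C2; should the process be stepwise, the Michael-type C3–C4 bond forms first and the phenoxide then closes on the silyloxocarbenium carbon C2 in a 6-exo-trig manner. The selectivity needed is regiochemical: the CH carbon bearing the methoxymethoxy group must bond to the methide carbon, and this is secured because the developing positive charge then sits on C2, where the silyloxy group and the para-benzyloxyphenyl ring both stabilise it, whereas the opposite orientation would leave it on a carbon with a single alkoxy donor. The two new stereocentres C2 and C3 arise in one suprafacial addition, so their relative configuration follows the Z geometry of 7; the product is racemic, and both centres are erased in step 11. Self-condensation of 13 is held back by releasing it in the presence of an excess of 7, the unreacted part of which should be recoverable.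

**Step 9**
Reactants: 14 5,7-bis(benzyloxy)-2-[4-(benzyloxy)-3-(methoxymethoxy)phenyl]-2-[(tert-butyldimethylsilyl)oxy]-3-(methoxymethoxy)chromane
Product: 15 5,7-bis(benzyloxy)-2-[4-(benzyloxy)-3-(methoxymethoxy)phenyl]-2-[(tert-butyldimethylsilyl)oxy]-3-(methoxymethoxy)chroman-4-ol (racemic mixture of diastereomers)
Conditions: DDQ (1.5 equiv), CH2Cl2–H2O (pH 7 buffer), 0 °C → rt
Reagents that add atoms: water, O
Why: Oxidative benzylic C–H functionalisation by hydride abstraction, as known for C4 of 5,7-dialkoxy flavans; DDQ removes hydride from C4 to give a cation stabilised by O1, O5 and O7, and water captures it. The new C4 stereocentre (attack expected anti to the C3 substituent) is not controlled and is removed in step 10; plain benzyl ethers and the acetals should not be attacked under buffered conditions.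

**Step 10**
Reactants: 15 5,7-bis(benzyloxy)-2-[4-(benzyloxy)-3-(methoxymethoxy)phenyl]-2-[(tert-butyldimethylsilyl)oxy]-3-(methoxymethoxy)chroman-4-ol
Product: 16 5,7-bis(benzyloxy)-2-[4-(benzyloxy)-3-(methoxymethoxy)phenyl]-2-[(tert-butyldimethylsilyl)oxy]-3-(methoxymethoxy)chroman-4-one (racemic)
Conditions: Dess–Martin periodinane, NaHCO3, CH2Cl2, 0 °C → rt
Reagents that add atoms: none
Why: Dess–Martin oxidation of a secondary benzylic alcohol to the aryl ketone under near-neutral conditions, which the silyl ketal, the acetals and the benzyl ethers tolerate. Partial loss of silanol from the β-silyloxy ketone would only anticipate step 11.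

**Step 11**
Reactants: 16 5,7-bis(benzyloxy)-2-[4-(benzyloxy)-3-(methoxymethoxy)phenyl]-2-[(tert-butyldimethylsilyl)oxy]-3-(methoxymethoxy)chroman-4-one
Product: 18 5,7-bis(benzyloxy)-2-[4-(benzyloxy)-3-hydroxyphenyl]-3-hydroxy-4H-chromen-4-one, via bis(methoxymethyl) flavone 17 (not isolated)
Conditions: HCl (2 M), MeOH–THF, 45 °C
Reagents that add atoms: none
Why: Acid-catalysed β-elimination of silanol from the β-silyloxy ketone gives chromone 17, a vinylogous ester and the thermodynamic sink, and acetal methanolysis then frees O3 and O3'. If the silyl ketal were hydrolysed first, the resulting 2-hydroxyflavanone and its open 1,3-diketone form would cyclodehydrate to the same chromone, as in the last stage of a Baker–Venkataraman flavone synthesis; benzyl ethers are stable to dilute acid.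

**Step 12**
Reactants: 18 5,7-bis(benzyloxy)-2-[4-(benzyloxy)-3-hydroxyphenyl]-3-hydroxy-4H-chromen-4-one
Product: 19 5,7-bis(benzyloxy)-2-[4-(benzyloxy)-3-(sulfooxy)phenyl]-4-oxo-4H-chromen-3-yl hydrogen sulfate
Conditions: SO3·NMe3 (10 equiv), Et3N, DMF, 55 °C
Reagents that add atoms: sulfur trioxide–trimethylamine complex, C[N+](C)(C)S(=O)(=O)[O-]
Why: O-Sulfation of a phenol and an enol hydroxyl with a sulfur trioxide amine complex; O3 and O3' are the only free hydroxyls, so excess reagent and warming can drive the hydrogen-bonded 3-hydroxyl to completion without any regiochemical question. The product would be handled as its bis(triethylammonium) salt.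

**Step 13**
Reactants: 19 5,7-bis(benzyloxy)-2-[4-(benzyloxy)-3-(sulfooxy)phenyl]-4-oxo-4H-chromen-3-yl hydrogen sulfate
Product: 20 quercetin 3,3'-bissulfate, 5,7-dihydroxy-2-[4-hydroxy-3-(sulfooxy)phenyl]-4-oxo-4H-chromen-3-yl hydrogen sulfate
Conditions: H2 (1 atm), Pd/C (10 %), MeOH–THF–H2O, rt; H+-form cation-exchange resin, H2O, 0 °C
Reagents that add atoms: none
Why: Hydrogenolysis of three benzyl aryl ethers over palladium on carbon; sulfate monoester salts are not reduced and the tetrasubstituted C2=C3 bond of the chromone should not be hydrogenated at atmospheric pressure. Brief cation exchange in the cold converts the salt into the acid form drawn.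

## Compound list

1 | 3',4'-dihydroxyacetophenone | CC(=O)c1ccc(O)c(O)c1 | starting material
2 | 1-[4-(benzyloxy)-3-hydroxyphenyl]ethan-1-one | CC(=O)c1ccc(OCc2ccccc2)c(O)c1 | intermediate
3 | trimethyl({1-[4-(benzyloxy)-3-(trimethylsilyloxy)phenyl]ethenyl}oxy)silane | C=C(O[Si](C)(C)C)c1ccc(OCc2ccccc2)c(O[Si](C)(C)C)c1 | intermediate
4 | 1-[4-(benzyloxy)-3-(trimethylsilyloxy)phenyl]-2-(trimethylsilyloxy)ethan-1-one | O=C(CO[Si](C)(C)C)c1ccc(OCc2ccccc2)c(O[Si](C)(C)C)c1 | intermediate
5 | 1-[4-(benzyloxy)-3-hydroxyphenyl]-2-hydroxyethan-1-one | O=C(CO)c1ccc(OCc2ccccc2)c(O)c1 | intermediate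
6 | 1-[4-(benzyloxy)-3-(methoxymethoxy)phenyl]-2-(methoxymethoxy)ethan-1-one | COCOCC(=O)c1ccc(OCc2ccccc2)c(OCOC)c1 | intermediate
7 | (Z)-tert-butyl{[1-(4-(benzyloxy)-3-(methoxymethoxy)phenyl)-2-(methoxymethoxy)ethenyl]oxy}dimethylsilane | COCO/C=C(\O[Si](C)(C)C(C)(C)C)c1ccc(OCc2ccccc2)c(OCOC)c1 | intermediate
8 | 2,4,6-trihydroxybenzaldehyde | O=Cc1c(O)cc(O)cc1O | starting material
9 | 2,4-bis(benzyloxy)-6-hydroxybenzaldehyde | O=Cc1c(O)cc(OCc2ccccc2)cc1OCc1ccccc1 | intermediate
10 | 3,5-bis(benzyloxy)-2-formylphenyl tert-butyl carbonate | O=Cc1c(OC(=O)OC(C)(C)C)cc(OCc2ccccc2)cc1OCc1ccccc1 | intermediate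
11 | 3,5-bis(benzyloxy)-2-(hydroxymethyl)phenyl tert-butyl carbonate | OCc1c(OC(=O)OC(C)(C)C)cc(OCc2ccccc2)cc1OCc1ccccc1 | intermediate
12 | chloromagnesium 3,5-bis(benzyloxy)-2-{[(tert-butoxycarbonyl)oxy]methyl}phenolate | CC(C)(C)OC(=O)OCc1c([O-])cc(OCc2ccccc2)cc1OCc1ccccc1.[Mg+2].[Cl-] | intermediate
13 | 3,5-bis(benzyloxy)-6-methylidenecyclohexa-2,4-dien-1-one | C=C1C(=O)C=C(OCc2ccccc2)C=C1OCc1ccccc1 | intermediate
14 | 5,7-bis(benzyloxy)-2-[4-(benzyloxy)-3-(methoxymethoxy)phenyl]-2-[(tert-butyldimethylsilyl)oxy]-3-(methoxymethoxy)chromane, racemic | COCOC1Cc2c(OCc3ccccc3)cc(OCc3ccccc3)cc2OC1(O[Si](C)(C)C(C)(C)C)c1ccc(OCc2ccccc2)c(OCOC)c1 | intermediate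
15 | 5,7-bis(benzyloxy)-2-[4-(benzyloxy)-3-(methoxymethoxy)phenyl]-2-[(tert-butyldimethylsilyl)oxy]-3-(methoxymethoxy)chroman-4-ol, racemic mixture of diastereomers | COCOC1C(O)c2c(OCc3ccccc3)cc(OCc3ccccc3)cc2OC1(O[Si](C)(C)C(C)(C)C)c1ccc(OCc2ccccc2)c(OCOC)c1 | intermediate
16 | 5,7-bis(benzyloxy)-2-[4-(benzyloxy)-3-(methoxymethoxy)phenyl]-2-[(tert-butyldimethylsilyl)oxy]-3-(methoxymethoxy)chroman-4-one, racemic | COCOC1C(=O)c2c(OCc3ccccc3)cc(OCc3ccccc3)cc2OC1(O[Si](C)(C)C(C)(C)C)c1ccc(OCc2ccccc2)c(OCOC)c1 | intermediate
17 | 5,7-bis(benzyloxy)-2-[4-(benzyloxy)-3-(methoxymethoxy)phenyl]-3-(methoxymethoxy)-4H-chromen-4-one | COCOc1c(-c2ccc(OCc3ccccc3)c(OCOC)c2)oc2cc(OCc3ccccc3)cc(OCc3ccccc3)c2c1=O | intermediate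
18 | 5,7-bis(benzyloxy)-2-[4-(benzyloxy)-3-hydroxyphenyl]-3-hydroxy-4H-chromen-4-one | O=c1c(O)c(-c2ccc(OCc3ccccc3)c(O)c2)oc2cc(OCc3ccccc3)cc(OCc3ccccc3)c12 | intermediate
19 | 5,7-bis(benzyloxy)-2-[4-(benzyloxy)-3-(sulfooxy)phenyl]-4-oxo-4H-chromen-3-yl hydrogen sulfate | O=c1c(OS(=O)(=O)O)c(-c2ccc(OCc3ccccc3)c(OS(=O)(=O)O)c2)oc2cc(OCc3ccccc3)cc(OCc3ccccc3)c12 | intermediate
20 | quercetin 3,3'-bissulfate, 5,7-dihydroxy-2-[4-hydroxy-3-(sulfooxy)phenyl]-4-oxo-4H-chromen-3-yl hydrogen sulfate | O=c1c(OS(=O)(=O)O)c(-c2ccc(O)c(OS(=O)(=O)O)c2)oc2cc(O)cc(O)c12 | target

## Step count and least certain steps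

Total: 13 steps. Longest linear sequence: 10 steps (steps 1 to 4, then 8 to 13). The ring A branch (steps 5 to 7) joins at step 8.

**Step 8 (key step).** The most likely failure is that the methide is consumed by self-condensation or by the tert-butoxide set free before the cycloaddition occurs. The dienophile is trisubstituted, its two oxygen donors polarise the double bond in opposite senses, and the methide is tempered by two alkoxy groups. Loss of the silyl group of 7 to magnesium alkoxides is a second risk. Fallback, setting out from 9 and returning at 14: reductive amination of 9 with dimethylamine and NaBH(OAc)3 would give the Mannich base 3,5-bis(benzyloxy)-2-[(dimethylamino)methyl]phenol F1. N-Methylation with iodomethane would give [2,4-bis(benzyloxy)-6-hydroxybenzyl]trimethylammonium iodide F2. Warming F2 with 7 and i-Pr2NEt in acetonitrile should expel trimethylamine and release methide 13 slowly, at a temperature at which the cycloaddition can keep pace and with no alkoxide nucleophile present, to give 14. This replaces the low-temperature magnesium trigger by a slow base-induced release from an ammonium salt.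

**Step 9.** What may go wrong is ionisation of the silyl ketal by the acidic hydroquinone, loss of a proton from the C4 cation towards C3 instead of capture by water, or slow oxidative attack on the benzyl ethers. Fallback, setting out from 14 and returning at 17: pyridinium p-toluenesulfonate in hot toluene over molecular sieves should expel silanol from the ketal to give the enol ether 5,7-bis(benzyloxy)-2-[4-(benzyloxy)-3-(methoxymethoxy)phenyl]-3-(methoxymethoxy)-4H-chromene F3. Its doubly activated C4 methylene would then be oxidised with tert-butyl hydroperoxide and catalytic CuI (peroxidation of the allylic and benzylic position, then collapse of the peroxide to the ketone) to give 17, which is carried through the acid treatment of step 11. Here the order is reversed, with elimination first and a radical C–H oxidation in place of hydride abstraction. It is held in reserve because the intermediate allyl radical is shared between C4 and C2.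

**Step 7.** What may go wrong is transfer of the carbonate to the benzylic oxygen during reduction or work-up, with premature release and loss of the methide, or deoxygenation of the very electron-rich benzylic position by the borane. Fallback, setting out from 9 and returning at 14: NaBH4 in methanol should reduce the free salicylaldehyde 9 to the saligenin 3,5-bis(benzyloxy)-2-(hydroxymethyl)phenol F4. Heating F4 with 7 in toluene over molecular sieves would dehydrate it thermally to methide 13, which is trapped by 7 to give 14. Compounds 10 and 11 are bypassed, and no carbonate has to survive a hydride.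

**Step 12.** What may go wrong is incomplete sulfation of the chelated 3-hydroxyl, or loss of the 3-O-sulfate during isolation, giving mixtures of ionic mono- and bis-sulfates that are hard to separate. Fallback, setting out from 18 and returning at 19: 2,2,2-trichloroethyl chlorosulfate with Et3N and DMAP in THF would convert both hydroxyls into neutral sulfate diesters, giving 5,7-bis(benzyloxy)-2-{4-(benzyloxy)-3-[(2,2,2-trichloroethoxy)sulfonyloxy]phenyl}-4-oxo-4H-chromen-3-yl 2,2,2-trichloroethyl sulfate F5. F5 can be purified on silica until bis-functionalisation is complete. Zn with ammonium formate in methanol would then remove both trichloroethyl groups reductively to give 19.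

## Further compounds

F1 | step 8 | 3,5-bis(benzyloxy)-2-[(dimethylamino)methyl]phenol | CN(C)Cc1c(O)cc(OCc2ccccc2)cc1OCc1ccccc1
F2 | step 8 | [2,4-bis(benzyloxy)-6-hydroxybenzyl]trimethylammonium iodide | C[N+](C)(C)Cc1c(O)cc(OCc2ccccc2)cc1OCc1ccccc1.[I-]
F3 | step 9 | 5,7-bis(benzyloxy)-2-[4-(benzyloxy)-3-(methoxymethoxy)phenyl]-3-(methoxymethoxy)-4H-chromene | COCOC1=C(c2ccc(OCc3ccccc3)c(OCOC)c2)Oc2cc(OCc3ccccc3)cc(OCc3ccccc3)c2C1
F4 | step 7 | 3,5-bis(benzyloxy)-2-(hydroxymethyl)phenol | OCc1c(O)cc(OCc2ccccc2)cc1OCc1ccccc1
F5 | step 12 | 5,7-bis(benzyloxy)-2-{4-(benzyloxy)-3-[(2,2,2-trichloroethoxy)sulfonyloxy]phenyl}-4-oxo-4H-chromen-3-yl 2,2,2-trichloroethyl sulfate | O=c1c(OS(=O)(=O)OCC(Cl)(Cl)Cl)c(-c2ccc(OCc3ccccc3)c(OS(=O)(=O)OCC(Cl)(Cl)Cl)c2)oc2cc(OCc3ccccc3)cc(OCc3ccccc3)c12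
A1 | alternative 1 | quercetin, 2-(3,4-dihydroxyphenyl)-3,5,7-trihydroxy-4H-chromen-4-one | O=c1c(O)c(-c2ccc(O)c(O)c2)oc2cc(O)cc(O)c12
A2 | alternative 1 | 5,7-bis(benzyloxy)-2-(3,4-dihydroxyphenyl)-4-oxo-4H-chromen-3-yl 2,2,2-trichloroethyl sulfate | O=c1c(OS(=O)(=O)OCC(Cl)(Cl)Cl)c(-c2ccc(O)c(O)c2)oc2cc(OCc3ccccc3)cc(OCc3ccccc3)c12
A3 | alternative 1 | 5,7-bis(benzyloxy)-2-(2,2-dioxido-1,3,2-benzodioxathiol-5-yl)-4-oxo-4H-chromen-3-yl 2,2,2-trichloroethyl sulfate | O=c1c(OS(=O)(=O)OCC(Cl)(Cl)Cl)c(-c2ccc3OS(=O)(=O)Oc3c2)oc2cc(OCc3ccccc3)cc(OCc3ccccc3)c12
A4 | alternative 2 | methyl (E)-9-[4-(benzyloxy)-3-(methoxymethoxy)phenyl]-3,5,7-trioxonon-8-enoate | COC(=O)CC(=O)CC(=O)CC(=O)/C=C/c1ccc(OCc2ccccc2)c(OCOC)c1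
A5 | alternative 2 | racemic 2-[4-(benzyloxy)-3-(methoxymethoxy)phenyl]-5,7-dihydroxychroman-4-one | O=C1CC(c2ccc(OCc3ccccc3)c(OCOC)c2)Oc2cc(O)cc(O)c12
A6 | alternative 3 | 1,3,5-tris(benzyloxy)-2-iodobenzene | Ic1c(OCc2ccccc2)cc(OCc2ccccc2)cc1OCc1ccccc1
A7 | alternative 3 | racemic 1-[2,4,6-tris(benzyloxy)phenyl]-3-[4-(benzyloxy)-3-(methoxymethoxy)phenyl]-2-(methoxymethoxy)propane-1,3-dione | COCOC(C(=O)c1c(OCc2ccccc2)cc(OCc2ccccc2)cc1OCc1ccccc1)C(=O)c1ccc(OCc2ccccc2)c(OCOC)c1
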